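**Strategy.** The route rests on disconnecting C2–C3 of ring C, the pyranone of the 4-methoxyphenyl flavanone. C3 is α to C4=O but also β to C4''=O of the second flavanone (pyranone ring F, 4-hydroxyphenyl ring E), so it can serve as the β-carbon of an exocyclic enone C3=C3'' on ring F, while C2, which carries O1 and anisyl ring B, is an α-aryloxybenzyl radical released from a carboxylic acid. The key step, a photoredox decarboxylative 6-exo radical conjugate addition, closes ring C, sets C2 and C3 under control of the axial ring E on C2'' and expels the activating carboxyl group as CO2. Its precursor is an (E)-3-aroylmethylene derivative of dibenzylated (2S)-naringenin bearing an aryloxy(4-methoxyphenyl)acetic acid.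

Key step: step 8

Remark (assumption): commercial (2S)-naringenin is taken to be of high enantiomeric purity; its ee should be checked and, if needed, upgraded by crystallisation before use.

Remark (locants): unprimed locants and rings A, B, C belong to the 4-methoxyphenyl flavanone; double-primed locants and rings D, E, F belong to the 4-hydroxyphenyl flavanone. Compounds 4, 5, 6, 10 and 11 are epimeric mixtures at the carboxyl-bearing carbon, which is erased in step 8.

Step 1
Reactants: 1 2,4,6-trihydroxyacetophenone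
Product: 2 1-[2,4-bis(benzyloxy)-6-hydroxyphenyl]ethan-1-one
Conditions: BnBr (2.05 equiv), K2CO3 (2.2 equiv), DMF, rt
Reagents that add atoms: benzyl bromide, BrCc1ccccc1
Why: Williamson etherification should take the para hydroxyl and one ortho hydroxyl, the remaining ortho hydroxyl being deactivated by its hydrogen bond to the acetyl group.

Step 2
Reactants: 2 1-[2,4-bis(benzyloxy)-6-hydroxyphenyl]ethan-1-one; 3 methyl 2-bromo-2-(4-methoxyphenyl)acetate
Product: 4 methyl 2-[2-acetyl-3,5-bis(benzyloxy)phenoxy]-2-(4-methoxyphenyl)acetate (racemic)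
Conditions: K2CO3, DMF, rt
Reagents that add atoms: none
Why: Williamson etherification of the remaining phenol with a highly reactive benzylic α-bromo ester should form the future O1–C2 bond; the new stereocentre is racemic and is erased in step 8.

Step 3
Reactants: 4 methyl 2-[2-acetyl-3,5-bis(benzyloxy)phenoxy]-2-(4-methoxyphenyl)acetate
Product: 5 2-[2-acetyl-3,5-bis(benzyloxy)phenoxy]-2-(4-methoxyphenyl)acetic acid
Conditions: LiOH·H2O, THF/MeOH/H2O, 0 °C to rt; then 1 M HCl
Reagents that add atoms: lithium hydroxide, [Li+].[OH-]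
Why: Saponification of the methyl ester is done here, while the molecule still has no base-sensitive enone, so that the free acid can be carried to the key step.

Step 4
Reactants: 5 2-[2-acetyl-3,5-bis(benzyloxy)phenoxy]-2-(4-methoxyphenyl)acetic acid
Product: 6 2-[3,5-bis(benzyloxy)-2-(2-oxoacetyl)phenoxy]-2-(4-methoxyphenyl)acetic acid (handled as its aldehyde hydrate)
Conditions: SeO2 (1.5 equiv), 1,4-dioxane/H2O (20:1), 90 °C
Reagents that add atoms: selenium dioxide, O=[Se]=O
Why: Riley oxidation of the aryl methyl ketone should give the aryl glyoxal, whose aldehyde carbon becomes C3; benzyl ethers and the acid are expected to survive.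

Step 5
Reactants: 7 (2S)-naringenin
Product: 8 (2S)-7-(benzyloxy)-2-[4-(benzyloxy)phenyl]-5-hydroxychroman-4-one
Conditions: BnOH (2.2 equiv), PPh3 (2.2 equiv), DIAD (2.2 equiv), THF, 0 °C to rt
Reagents that add atoms: benzyl alcohol, OCc1ccccc1
Why: Mitsunobu etherification alkylates the 7- and 4'-hydroxyls under essentially neutral conditions, so no free phenoxide can open ring F and C2'' should keep its configuration; the chelated 5-hydroxyl does not react.

Step 6
Reactants: 8 (2S)-7-(benzyloxy)-2-[4-(benzyloxy)phenyl]-5-hydroxychroman-4-one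
Product: 9 (2S)-7-(benzyloxy)-2-[4-(benzyloxy)phenyl]-4,5-bis(trimethylsilyloxy)-2H-chromene
Conditions: TMSOTf (2.4 equiv), Et3N (3 equiv), CH2Cl2, 0 °C; used crude
Reagents that add atoms: trimethylsilyl trifluoromethanesulfonate, C[Si](C)(C)OS(=O)(=O)C(F)(F)F
Why: Soft enolisation gives the silyl enol ether without a free enolate, which avoids β-elimination of the O1'' phenoxide and thus protects C2''; the 5-hydroxyl is silylated as well.

Step 7
Reactants: 9 (2S)-7-(benzyloxy)-2-[4-(benzyloxy)phenyl]-4,5-bis(trimethylsilyloxy)-2H-chromene; 6 2-[3,5-bis(benzyloxy)-2-(2-oxoacetyl)phenoxy]-2-(4-methoxyphenyl)acetic acid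
Product: 11 2-{3,5-bis(benzyloxy)-2-[(E)-2-{(2R)-7-(benzyloxy)-2-[4-(benzyloxy)phenyl]-5-hydroxy-4-oxochroman-3-ylidene}acetyl]phenoxy}-2-(4-methoxyphenyl)acetic acid (C2'' unchanged in space; the descriptor changes by priority only), via aldol adduct 10 (not isolated)
Conditions: Yb(OTf)3 (10 mol%), THF/H2O (9:1), rt; then TsOH·H2O (10 mol%), CH2Cl2, 4 Å MS, rt
Reagents that add atoms: none
Why: A lanthanide triflate-catalysed aqueous Mukaiyama aldol addition, which tolerates aldehyde hydrates and free acids, joins C3'' to the glyoxal carbon C3, and acid-catalysed dehydration should give the thermodynamically preferred (E)-ene-dione with the aroyl group trans to C4''=O.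

Step 8
Reactants: 11 2-{3,5-bis(benzyloxy)-2-[(E)-2-{(2R)-7-(benzyloxy)-2-[4-(benzyloxy)phenyl]-5-hydroxy-4-oxochroman-3-ylidene}acetyl]phenoxy}-2-(4-methoxyphenyl)acetic acid
Product: 13 (2S,3R)-5,7-bis(benzyloxy)-3-{(2S,3R)-7-(benzyloxy)-2-[4-(benzyloxy)phenyl]-5-hydroxy-4-oxochroman-3-yl}-2-(4-methoxyphenyl)chroman-4-one, via 2'',3''-cis epimer 12 (not isolated)
Conditions: Ir[dF(CF3)ppy]2(dtbbpy)PF6 (2 mol%), K2HPO4 (1.2 equiv), DMF (0.01 M), 450 nm LEDs, Ar, rt; then Et3N (1 equiv), CH2Cl2/MeOH, rt
Reagents that add atoms: none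
Why: The excited trivalent iridium photocatalyst oxidises the carboxylate of 11, CO2 is lost, and the α-aryloxy-4-methoxybenzyl radical at C2 adds to C3, the β-carbon of the enone C3=C3''–C4''=O, after which the C3'' α-keto radical is reduced to the enolate and protonated (decarboxylative Giese reaction; closest known type: photoredox conjugate addition of α-oxyalkyl radicals from α-oxy acids to enones). Ring C closes in the 6-exo-trig mode through the C2–C3 bond, 7-endo attack at the fully substituted C3'' being disfavoured. C3 is controlled by ring E on C2'', which allylic 1,3-strain with the (E)-aroyl group forces axial so that it shields one face of C3=C3'' and the radical should enter anti to it (3R). C2 is controlled by a chair-like transition state with the anisyl group and C3'' both pseudo-equatorial (2,3-trans, 2S), and the stereocentre at the carboxyl carbon is erased in the planar radical so both epimers of 11 converge. C3'' is expected to be protonated first anti to ring E (cis epimer 12) and, being α to the C4'' ketone, is equilibrated by Et3N to the diequatorial 2'',3''-trans arrangement (3''R). The step needs 6-exo regioselectivity, anti facial selectivity and trans ring closure; the first two are secured by the E geometry and the axial ring E of 11, the third only by the equatorial preference of the anisyl group.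

Step 9
Reactants: 13 (2S,3R)-5,7-bis(benzyloxy)-3-{(2S,3R)-7-(benzyloxy)-2-[4-(benzyloxy)phenyl]-5-hydroxy-4-oxochroman-3-yl}-2-(4-methoxyphenyl)chroman-4-one
Product: 14 (2S,3R)-5,7-dihydroxy-3-[(2S,3R)-5,7-dihydroxy-2-(4-hydroxyphenyl)-4-oxochroman-3-yl]-2-(4-methoxyphenyl)chroman-4-one (CNP0196568.1)
Conditions: H2 (1 atm), 10% Pd/C, EtOAc/MeOH (1:1), rt
Reagents that add atoms: none
Why: Neutral hydrogenolysis should remove the four O-benzyl groups without base, so that the free 4'''-phenol cannot open ring F, and should leave the methyl ether and all four stereocentres untouched.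

**Compound list**
1 | 2,4,6-trihydroxyacetophenone | CC(=O)c1c(O)cc(O)cc1O | starting material
2 | 1-[2,4-bis(benzyloxy)-6-hydroxyphenyl]ethan-1-one | CC(=O)c1c(O)cc(OCc2ccccc2)cc1OCc1ccccc1 | intermediate
3 | methyl 2-bromo-2-(4-methoxyphenyl)acetate (racemic) | COC(=O)C(Br)c1ccc(OC)cc1 | starting material
4 | methyl 2-[2-acetyl-3,5-bis(benzyloxy)phenoxy]-2-(4-methoxyphenyl)acetate (racemic) | COC(=O)C(Oc1cc(OCc2ccccc2)cc(OCc2ccccc2)c1C(C)=O)c1ccc(OC)cc1 | intermediate
5 | 2-[2-acetyl-3,5-bis(benzyloxy)phenoxy]-2-(4-methoxyphenyl)acetic acid (racemic) | OC(=O)C(Oc1cc(OCc2ccccc2)cc(OCc2ccccc2)c1C(C)=O)c1ccc(OC)cc1 | intermediate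
6 | 2-[3,5-bis(benzyloxy)-2-(2-oxoacetyl)phenoxy]-2-(4-methoxyphenyl)acetic acid (racemic; drawn as the aldehyde) | OC(=O)C(Oc1cc(OCc2ccccc2)cc(OCc2ccccc2)c1C(=O)C=O)c1ccc(OC)cc1 | intermediate
7 | (2S)-naringenin | O=C1C[C@@H](c2ccc(O)cc2)Oc2cc(O)cc(O)c21 | starting material
8 | (2S)-7-(benzyloxy)-2-[4-(benzyloxy)phenyl]-5-hydroxychroman-4-one | O=C1C[C@@H](c2ccc(OCc3ccccc3)cc2)Oc2cc(OCc3ccccc3)cc(O)c21 | intermediate
9 | (2S)-7-(benzyloxy)-2-[4-(benzyloxy)phenyl]-4,5-bis(trimethylsilyloxy)-2H-chromene | C[Si](C)(C)OC1=C[C@@H](c2ccc(OCc3ccccc3)cc2)Oc2cc(OCc3ccccc3)cc(O[Si](C)(C)C)c21 | intermediate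
10 | aldol adduct: 2-{3,5-bis(benzyloxy)-2-[2-hydroxy-2-{(2S)-7-(benzyloxy)-2-[4-(benzyloxy)phenyl]-5-hydroxy-4-oxochroman-3-yl}acetyl]phenoxy}-2-(4-methoxyphenyl)acetic acid (diastereomer mixture at C3, C3'' and the carboxyl carbon) | OC(=O)C(Oc1cc(OCc2ccccc2)cc(OCc2ccccc2)c1C(=O)C(O)C1C(=O)c2c(O)cc(OCc3ccccc3)cc2O[C@@H]1c1ccc(OCc2ccccc2)cc1)c1ccc(OC)cc1 | intermediate (not isolated)
11 | 2-{3,5-bis(benzyloxy)-2-[(E)-2-{(2R)-7-(benzyloxy)-2-[4-(benzyloxy)phenyl]-5-hydroxy-4-oxochroman-3-ylidene}acetyl]phenoxy}-2-(4-methoxyphenyl)acetic acid | OC(=O)C(Oc1cc(OCc2ccccc2)cc(OCc2ccccc2)c1C(=O)/C=C1/C(=O)c2c(O)cc(OCc3ccccc3)cc2O[C@@H]1c1ccc(OCc2ccccc2)cc1)c1ccc(OC)cc1 | intermediate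
12 | (2S,3R)-5,7-bis(benzyloxy)-3-{(2S,3S)-7-(benzyloxy)-2-[4-(benzyloxy)phenyl]-5-hydroxy-4-oxochroman-3-yl}-2-(4-methoxyphenyl)chroman-4-one (2'',3''-cis) | COc1ccc([C@H]2Oc3cc(OCc4ccccc4)cc(OCc4ccccc4)c3C(=O)[C@@H]2[C@@H]2C(=O)c3c(O)cc(OCc4ccccc4)cc3O[C@@H]2c2ccc(OCc3ccccc3)cc2)cc1 | intermediate (not isolated)
13 | (2S,3R)-5,7-bis(benzyloxy)-3-{(2S,3R)-7-(benzyloxy)-2-[4-(benzyloxy)phenyl]-5-hydroxy-4-oxochroman-3-yl}-2-(4-methoxyphenyl)chroman-4-one | COc1ccc([C@H]2Oc3cc(OCc4ccccc4)cc(OCc4ccccc4)c3C(=O)[C@@H]2[C@H]2C(=O)c3c(O)cc(OCc4ccccc4)cc3O[C@@H]2c2ccc(OCc3ccccc3)cc2)cc1 | intermediate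
14 | (2S,3R)-5,7-dihydroxy-3-[(2S,3R)-5,7-dihydroxy-2-(4-hydroxyphenyl)-4-oxochroman-3-yl]-2-(4-methoxyphenyl)chroman-4-one | COc1ccc([C@H]2Oc3cc(O)cc(O)c3C(=O)[C@@H]2[C@H]2C(=O)c3c(O)cc(O)cc3O[C@@H]2c2ccc(O)cc2)cc1 | target

**Step count.** Total: 9 steps. Longest linear sequence: 7 steps (1, 2, 3, 4, 7, 8, 9).

**Steps most likely to fail**

1. Step 8 (key step). The photocatalyst may sensitise E/Z isomerisation of the ene-dione before the radical is formed, which would erode the facial bias. The doubly stabilised radical may also add slowly, and ring closure may be partly cis, which would set C2 wrongly and cannot be corrected later. Fallback, from 11 back to 13: the acid would be coupled with 1-hydroxypyridine-2(1H)-thione (DCC, CH2Cl2, dark) to the Barton thiohydroxamate ester F1. Thermal chain decarboxylation at high dilution (benzene, 80 °C, no sensitiser) should generate the same C2 radical from the intact E isomer; after 6-exo closure the C3'' radical is trapped by pyridylthio transfer as the C3'' pyridyl sulfide F2. Bu3SnH/AIBN would then cleave the C–S bond, and Et3N in CH2Cl2/MeOH would equilibrate C3'' to give 13.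

2. Step 7. Hydrolysis of the silyl enol ether may outrun the aldol addition in the aqueous acidic medium. The acid-catalysed dehydration may also move the double bond into ring F (flavone formation, loss of C2'') or lead to a furan. Fallback, from 4 and 8 back to 11: ester 4 would be oxidised with SeO2 to the glyoxal methyl ester F3. Ketone 8 would be converted with Bu2BOTf/i-Pr2NEt (CH2Cl2, −78 °C) into its boron enolate and added to F3 to give the aldol adduct methyl ester F4. MsCl/Et3N would eliminate by the E1cB path to the (E)-ene-dione methyl ester F5, and Me3SnOH (1,2-dichloroethane, 60 °C) would unmask the acid 11 under near-neutral conditions.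

3. Step 9. Hydrogenolysis of the benzylic C2–O1 and C2''–O1'' bonds (ring opening to dihydrochalcones) may compete with debenzylation; the anisyl-substituted C2–O1 bond is the more exposed. Fallback, from 13 directly to 14: Lewis acid cleavage with BCl3 and pentamethylbenzene as cation scavenger (CH2Cl2, −78 °C) would remove the four benzyl groups without hydrogen and should spare the 4'-methyl ether; this fallback makes no new compound (F0).

**Further compounds**
F1 | step 8 | 2-thioxopyridin-1(2H)-yl ester of acid 11 (Barton ester) | S=C1C=CC=CN1OC(=O)C(Oc1cc(OCc2ccccc2)cc(OCc2ccccc2)c1C(=O)/C=C1/C(=O)c2c(O)cc(OCc3ccccc3)cc2O[C@@H]1c1ccc(OCc2ccccc2)cc1)c1ccc(OC)cc1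
F2 | step 8 | 3''-(pyridin-2-ylsulfanyl) derivative of 13 (epimer mixture at C3'') | COc1ccc([C@H]2Oc3cc(OCc4ccccc4)cc(OCc4ccccc4)c3C(=O)[C@@H]2C2(Sc3ccccn3)C(=O)c3c(O)cc(OCc4ccccc4)cc3O[C@@H]2c2ccc(OCc3ccccc3)cc2)cc1
F3 | step 7 | methyl 2-[3,5-bis(benzyloxy)-2-(2-oxoacetyl)phenoxy]-2-(4-methoxyphenyl)acetate | COC(=O)C(Oc1cc(OCc2ccccc2)cc(OCc2ccccc2)c1C(=O)C=O)c1ccc(OC)cc1
F4 | step 7 | methyl ester of aldol adduct 10 (diastereomer mixture) | COC(=O)C(Oc1cc(OCc2ccccc2)cc(OCc2ccccc2)c1C(=O)C(O)C1C(=O)c2c(O)cc(OCc3ccccc3)cc2O[C@@H]1c1ccc(OCc2ccccc2)cc1)c1ccc(OC)cc1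
F5 | step 7 | methyl ester of (E)-ene-dione acid 11 | COC(=O)C(Oc1cc(OCc2ccccc2)cc(OCc2ccccc2)c1C(=O)/C=C1/C(=O)c2c(O)cc(OCc3ccccc3)cc2O[C@@H]1c1ccc(OCc2ccccc2)cc1)c1ccc(OC)cc1
F0 | step 9 | none | none
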